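## Retrosynthetic overview

1. The C40 skeleton is cut into C15 (acyloxy ring half) + C10 trienedial + C15 (hydroxy-cyclohex-2-ene half), joined by two Wittig olefinations (C11=C12, then C11'=C12'). The palmitate is in place before the first one.
2. The acyloxy-trimethylcyclohexene ring is not made as a six-membered ring. A 1,3,3-trimethylbicyclo[3.1.0]hexan-2-ol (cyclopentane C1–C2–C3–C5–C6 carrying a C3–C4–C5 cyclopropane) is opened by acid with capture of palmitic acid at C3. The enabling feature is the homoallylic array C3(O-acyl)–C4H2–C5(CH3)=C6 of that ring, which can be folded back into a cyclopropylcarbinyl cation at C6.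
3. The bicyclic ketone comes from 2-methylcyclopent-2-enone (CBS reduction, OH-directed cyclopropanation, oxidation, gem-dimethylation). The side chain comes from (E)-3-methylpent-2-en-4-yn-1-ol (acetylide addition, Red-Al).
4. The hydroxy-cyclohex-2-ene half comes from (±)-α-ionone: HWE chain extension, allylic oxidation, reagent-controlled CBS reduction with separation of diastereomers, DIBAL.
5. Ring order: the cyclohex-2-ene ring and the cyclopentene are bought; the cyclopropane is added in step 2; the six-membered acyloxy ring appears last, in step 8.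

Key step: step 8

Remark: ring positions are given in carotenoid numbering (C1 = CMe2, C2 = CH2, C3 = CH–O, C4 = CH2, C5 = C–CH3, C6 = ring carbon bearing the chain; primed numbers for the hydroxy-cyclohex-2-ene ring); Z isomers at the Wittig-formed C11=C12 and C11'=C12' bonds are assumed to equilibrate to E on heating, as is usual for these hindered positions.

## Route

Step 1
Reactants: 1 2-methylcyclopent-2-en-1-one
Product: 2 (R)-2-methylcyclopent-2-en-1-ol
Conditions: (S)-Me-CBS (10 mol %), catecholborane, toluene, −78 °C; MeOH, then aq. NaOH wash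
Reagents that add atoms: none
Why: CBS reduction in which the α-methyl-substituted alkenyl flank acts as the large group, so the (S)-catalyst should give the (R)-allylic alcohol, the centre from which all chirality of the acyloxy ring is relayed.

Step 2
Reactants: 2 (R)-2-methylcyclopent-2-en-1-ol
Product: 3 (1S,2R,5R)-1-methylbicyclo[3.1.0]hexan-2-ol (OH cis to the cyclopropane CH2)
Conditions: Et2Zn, CH2I2, CH2Cl2, 0 °C
Reagents that add atoms: diiodomethane ICI
Why: Hydroxyl-directed Simmons–Smith (Furukawa) cyclopropanation; the zinc alkoxide delivers CH2 to the alkene face syn to the oxygen, so both ring-fusion centres follow from the carbinol configuration.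

Step 3
Reactants: 3 (1S,2R,5R)-1-methylbicyclo[3.1.0]hexan-2-ol
Product: 4 (1S,5R)-1-methylbicyclo[3.1.0]hexan-2-one
Conditions: Dess–Martin periodinane, NaHCO3, CH2Cl2, 0 °C → rt
Reagents that add atoms: none
Why: Dess–Martin oxidation of the secondary cyclopropylcarbinol under buffered conditions; the directing carbinol is erased while the two cyclopropane centres (one quaternary, one β to the carbonyl) cannot epimerise.

Step 4
Reactants: 4 (1S,5R)-1-methylbicyclo[3.1.0]hexan-2-one
Product: 6 (1S,5S)-1,3,3-trimethylbicyclo[3.1.0]hexan-2-one, via monomethyl ketone 5 (not isolated)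
Conditions: LDA, THF, −78 °C, then MeI; second charge of LDA, then MeI, DMPU, −78 → 0 °C (one pot)
Reagents that add atoms: iodomethane CI
Why: Kinetic enolate alkylation carried out twice; C3 is the only enolisable position because C1 is a quaternary cyclopropane carbon, so exhaustive methylation can only give the 3,3-dimethyl ketone and leaves the cyclopropane centres untouched.

Step 5
Reactants: 6 (1S,5S)-1,3,3-trimethylbicyclo[3.1.0]hexan-2-one; 7 (E)-3-methylpent-2-en-4-yn-1-ol
Product: 9 (1S,2R,5S)-2-[(E)-5-hydroxy-3-methylpent-3-en-1-yn-1-yl]-1,3,3-trimethylbicyclo[3.1.0]hexan-2-ol, via dilithio acetylide 8 (not isolated)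
Conditions: 7, n-BuLi (2 equiv per 7), THF, −78 → 0 °C; then 6, 0 °C → rt; H2O
Reagents that add atoms: none
Why: 1,2-Addition of a lithium acetylide to a ketone without α-hydrogen (no enolisation possible); attack is expected anti to the cyclopropane CH2, and the carbinol configuration is of no consequence because it is destroyed in step 8.

Step 6
Reactants: 9 (1S,2R,5S)-2-[(E)-5-hydroxy-3-methylpent-3-en-1-yn-1-yl]-1,3,3-trimethylbicyclo[3.1.0]hexan-2-ol
Product: 10 (1S,2R,5S)-2-[(1E,3E)-5-hydroxy-3-methylpenta-1,3-dien-1-yl]-1,3,3-trimethylbicyclo[3.1.0]hexan-2-ol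
Conditions: Red-Al, THF, 0 °C → rt; aq. Rochelle salt
Reagents that add atoms: none
Why: Alkoxide-directed trans-hydroalumination of the propargylic alcohol with Red-Al gives the (E)-alkene after protonolysis, a reduction established for 1-(3-methylpent-3-en-1-ynyl)cycloalkanols with a free primary hydroxyl; the cyclopropane and the trisubstituted alkene are inert.

Step 7
Reactants: 10 (1S,2R,5S)-2-[(1E,3E)-5-hydroxy-3-methylpenta-1,3-dien-1-yl]-1,3,3-trimethylbicyclo[3.1.0]hexan-2-ol
Product: 11 (2E,4E)-5-[(1S,2R,5S)-2-hydroxy-1,3,3-trimethylbicyclo[3.1.0]hexan-2-yl]-3-methylpenta-2,4-dien-1-yl acetate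
Conditions: Ac2O, pyridine, DMAP (cat.), CH2Cl2, 0 °C; chromatography on Et3N-deactivated silica
Reagents that add atoms: acetic anhydride CC(=O)OC(C)=O
Why: Chemoselective acetylation of the primary allylic alcohol; the tertiary, doubly neopentyl carbinol does not acylate, and the acetate both removes the primary oxygen as a competing nucleophile in step 8 and serves as the leaving group in step 9.

Step 8
Reactants: 11 (2E,4E)-5-[(1S,2R,5S)-2-hydroxy-1,3,3-trimethylbicyclo[3.1.0]hexan-2-yl]-3-methylpenta-2,4-dien-1-yl acetate; 12 palmitic acid (hexadecanoic acid)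
Product: 14 (1R)-4-[(1E,3E)-5-acetoxy-3-methylpenta-1,3-dien-1-yl]-3,5,5-trimethylcyclohex-3-en-1-yl hexadecanoate, via cyclopropylcarbinyl cation 13 (not isolated)
Conditions: 12 (4 equiv), Sc(OTf)3 (5 mol %), 4 Å MS, CH2Cl2, −20 → 0 °C; Et3N quench
Reagents that add atoms: none
Why: Ionisation of the tertiary, dienyl-substituted cyclopropylcarbinol gives cation 13, whose charge is shared with the cyclopropane bonds; palmitic acid attacks the secondary cyclopropane carbon C3 from the side opposite to the breaking C3–C5 bond, the electrons of that bond become the C5=C6 double bond, and the five-membered ring (C1, C2, C3, C5, C6) becomes the six-membered ring with the former cyclopropane CH2 as C4. The closest known reaction type is the cyclopropylcarbinyl-to-homoallyl rearrangement with an external nucleophile (i-steroid rearrangement of 3,5-cyclo-6-ols to 3β-acyloxy-Δ5-steroids, ring enlargement of sabinene hydrate to terpinen-4-ol, Julia olefin synthesis). No ring is closed: the ring is enlarged by cleavage of the bond shared by the three- and five-membered rings. The new stereocentre C3 is set stereospecifically by inversion at the cyclopropane CH, so the configuration installed in step 2 should be translated into 3R. The step needs cleavage of the internal C3–C5 bond and not the external C4–C5 bond, and capture at C3 and not at C6, C8 or C10: the first is secured because C3 is secondary and C4 primary, the second because esters formed at the tertiary or allylic positions re-ionise under the conditions whereas the homoallylic ester cannot, which makes the strain-free, conjugated triene the sink. The carbinol configuration at C6 is lost in the planar cation and does not matter.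

Step 9
Reactants: 14 (1R)-4-[(1E,3E)-5-acetoxy-3-methylpenta-1,3-dien-1-yl]-3,5,5-trimethylcyclohex-3-en-1-yl hexadecanoate
Product: 15 [(2E,4E)-5-[(4R)-4-(hexadecanoyloxy)-2,6,6-trimethylcyclohex-1-en-1-yl]-3-methylpenta-2,4-dien-1-yl]triphenylphosphonium bromide
Conditions: PPh3·HBr, CH2Cl2, 0 °C → rt; crystallisation (EtOAc/hexane)
Reagents that add atoms: triphenylphosphine hydrobromide [Br-].c1ccc(cc1)[PH+](c1ccccc1)c1ccccc1
Why: Allylic phosphonium salt formation by SN1-type ionisation of the primary allylic acetate and capture of the trienyl cation by PPh3 at its unhindered primary terminus, as known for polyenyl allylic acetates such as retinyl acetate; the homoallylic secondary palmitate cannot ionise, and crystallisation should remove any 9Z isomer.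

Step 10
Reactants: 15 the C15 phosphonium bromide; 16 (2E,4E,6E)-2,7-dimethylocta-2,4,6-trienedial
Product: 18 (3R)-3-(hexadecanoyloxy)-12'-apo-β-caroten-12'-al, via phosphorus ylide 17 (not isolated)
Conditions: 16 (2.5 equiv), 1,2-epoxybutane, i-PrOH/CH2Cl2, 40 °C; then brief reflux in heptane
Reagents that add atoms: none
Why: Wittig olefination of a semi-stabilised allylic ylide generated by the epoxide method (bromide opens the epoxide and the alkoxide formed deprotonates the salt), which keeps the medium nearly neutral for the two esters; the excess of symmetric dialdehyde secures mono-olefination and the hindered 11Z isomer should equilibrate to 11E on warming.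

Step 11
Reactants: 18 (3R)-3-(hexadecanoyloxy)-12'-apo-β-caroten-12'-al
Product: 19 (3R)-3-(hexadecanoyloxy)-12'-apo-β-caroten-12'-ol
Conditions: NaBH4, THF/EtOH, −10 → 0 °C
Reagents that add atoms: none
Why: Sodium borohydride 1,2-reduction of the polyene aldehyde, chemoselective over the saturated ester.

Step 12
Reactants: 19 (3R)-3-(hexadecanoyloxy)-12'-apo-β-caroten-12'-ol
Product: 20 [(3R)-3-(hexadecanoyloxy)-12'-apo-β-caroten-12'-yl]triphenylphosphonium bromide
Conditions: PPh3·HBr, CH2Cl2/MeOH (10:1), 0 °C → rt, dark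
Reagents that add atoms: triphenylphosphine hydrobromide [Br-].c1ccc(cc1)[PH+](c1ccccc1)c1ccccc1
Why: Allylic phosphonium salt formation from a polyenyl carbinol (SN1 through the delocalised cation with capture at the primary terminus), the standard entry to retinyl-type Wittig salts; the secondary palmitate should be stable to the weakly acidic reagent.

Step 13
Reactants: 21 (±)-α-ionone
Product: 22 (±)-(2E,4E)-3-methyl-5-(2,6,6-trimethylcyclohex-2-en-1-yl)penta-2,4-dienenitrile
Conditions: (EtO)2P(O)CH2CN, NaH, THF, 0 °C → rt; chromatography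
Reagents that add atoms: diethyl (cyanomethyl)phosphonate CCOP(=O)(CC#N)OCC
Why: Horner–Wadsworth–Emmons olefination of the methyl ketone, expected to give mainly the (9'E)-nitrile (the minor 9'Z isomer is removed by chromatography); the ring stereocentre is not touched and stays racemic.

Step 14
Reactants: 22 (±)-(2E,4E)-3-methyl-5-(2,6,6-trimethylcyclohex-2-en-1-yl)penta-2,4-dienenitrile
Product: 23 (±)-(2E,4E)-3-methyl-5-(2,6,6-trimethyl-4-oxocyclohex-2-en-1-yl)penta-2,4-dienenitrile
Conditions: 70 % aq. t-BuOOH, aq. NaOCl, K2CO3, MeCN, −5 → 0 °C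
Reagents that add atoms: tert-butyl hydroperoxide CC(C)(C)OO
Why: Radical allylic C–H oxidation by t-BuOO• at the ring CH2 next to the trisubstituted alkene, the least hindered allylic methylene, gives the ring enone, as established for α-ionone derivatives.

Step 15
Reactants: 23 (±)-(2E,4E)-3-methyl-5-(2,6,6-trimethyl-4-oxocyclohex-2-en-1-yl)penta-2,4-dienenitrile
Product: 24 (2E,4E)-5-[(1R,4R)-4-hydroxy-2,6,6-trimethylcyclohex-2-en-1-yl]-3-methylpenta-2,4-dienenitrile
Conditions: (S)-Me-CBS (20 mol %), catecholborane, toluene/CH2Cl2, −78 °C; chromatographic separation of the trans alcohol from the cis diastereomer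
Reagents that add atoms: none
Why: CBS reduction under reagent control: with the alkenyl flank as the large group the (S)-catalyst should give the (3'R)-carbinol from both enantiomers of 23, so the (6'R) enantiomer affords trans-24 and the (6'S) enantiomer the separable cis diastereomer; this sets C3' and selects C6'.

Step 16
Reactants: 24 (2E,4E)-5-[(1R,4R)-4-hydroxy-2,6,6-trimethylcyclohex-2-en-1-yl]-3-methylpenta-2,4-dienenitrile
Product: 26 (2E,4E)-5-[(1R,4R)-4-hydroxy-2,6,6-trimethylcyclohex-2-en-1-yl]-3-methylpenta-2,4-dienal, via aldimine 25 (not isolated)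
Conditions: DIBAL-H (2.5 equiv), CH2Cl2, −78 → −40 °C; aq. Rochelle salt
Reagents that add atoms: water O
Why: DIBAL partial reduction of the nitrile to the aluminium imine, hydrolysed on work-up to the aldehyde; the first equivalent of hydride is consumed by the hydroxyl, and the mild tartrate work-up should neither ionise the allylic alcohol nor epimerise C6'.

Step 17
Reactants: 20 the C25 phosphonium bromide; 26 (2E,4E)-5-[(1R,4R)-4-hydroxy-2,6,6-trimethylcyclohex-2-en-1-yl]-3-methylpenta-2,4-dienal
Product: 28 (3R,3'R,6'R)-3'-hydroxy-β,ε-caroten-3-yl hexadecanoate (lutein 3-O-palmitate), via phosphorus ylide 27 (not isolated)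
Conditions: 1,2-epoxybutane, EtOH/CH2Cl2, reflux; then reflux in n-heptane (Z → E), crystallisation under N2 in the dark
Reagents that add atoms: none
Why: Wittig olefination by the epoxide method joins C11' and C12' under nearly neutral conditions that spare the palmitate, the free allylic 3'-hydroxyl and the doubly allylic C6'–H; the 11'Z isomer should be converted thermally into the all-E polyene, so no stereocentre is affected.

## Compound list

1 | 2-methylcyclopent-2-en-1-one | CC1=CCCC1=O | starting material
2 | (R)-2-methylcyclopent-2-en-1-ol | O[C@@H]1CCC=C1C | intermediate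
3 | (1S,2R,5R)-1-methylbicyclo[3.1.0]hexan-2-ol | O[C@@H]1CC[C@@H]2C[C@]12C | intermediate
4 | (1S,5R)-1-methylbicyclo[3.1.0]hexan-2-one | O=C1CC[C@@H]2C[C@]12C | intermediate
5 | (1S,5R)-1,3-dimethylbicyclo[3.1.0]hexan-2-one, mixture of C3 epimers (not isolated) | O=C1C(C)C[C@@H]2C[C@]12C | intermediate
6 | (1S,5S)-1,3,3-trimethylbicyclo[3.1.0]hexan-2-one | O=C1C(C)(C)C[C@@H]2C[C@]12C | intermediate
7 | (E)-3-methylpent-2-en-4-yn-1-ol | C#C/C(C)=C/CO | starting material
8 | dilithio derivative of 7 (lithium alkoxide, lithium acetylide; not isolated) | [Li]C#C/C(C)=C/CO[Li] | intermediate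
9 | (1S,2R,5S)-2-[(E)-5-hydroxy-3-methylpent-3-en-1-yn-1-yl]-1,3,3-trimethylbicyclo[3.1.0]hexan-2-ol | O[C@]1(C#C/C(C)=C/CO)C(C)(C)C[C@@H]2C[C@]12C | intermediate
10 | (1S,2R,5S)-2-[(1E,3E)-5-hydroxy-3-methylpenta-1,3-dien-1-yl]-1,3,3-trimethylbicyclo[3.1.0]hexan-2-ol | O[C@]1(/C=C/C(C)=C/CO)C(C)(C)C[C@@H]2C[C@]12C | intermediate
11 | (2E,4E)-5-[(1S,2R,5S)-2-hydroxy-1,3,3-trimethylbicyclo[3.1.0]hexan-2-yl]-3-methylpenta-2,4-dien-1-yl acetate | O[C@]1(/C=C/C(C)=C/COC(C)=O)C(C)(C)C[C@@H]2C[C@]12C | intermediate
12 | palmitic acid (hexadecanoic acid) | CCCCCCCCCCCCCCCC(=O)O | starting material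
13 | tertiary cyclopropylcarbinyl/pentadienyl cation from 11 (not isolated) | CC(=O)OC/C=C(C)/C=C/[C+]1C(C)(C)C[C@@H]2C[C@]12C | intermediate
14 | (1R)-4-[(1E,3E)-5-acetoxy-3-methylpenta-1,3-dien-1-yl]-3,5,5-trimethylcyclohex-3-en-1-yl hexadecanoate | CCCCCCCCCCCCCCCC(=O)O[C@@H]1CC(C)=C(/C=C/C(C)=C/COC(C)=O)C(C)(C)C1 | intermediate
15 | [(2E,4E)-5-[(4R)-4-(hexadecanoyloxy)-2,6,6-trimethylcyclohex-1-en-1-yl]-3-methylpenta-2,4-dien-1-yl]triphenylphosphonium bromide | CCCCCCCCCCCCCCCC(=O)O[C@@H]1CC(C)=C(/C=C/C(C)=C/C[P+](c2ccccc2)(c2ccccc2)c2ccccc2)C(C)(C)C1.[Br-] | intermediate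
16 | (2E,4E,6E)-2,7-dimethylocta-2,4,6-trienedial | O=C/C(C)=C/C=C/C=C(C)/C=O | starting material
17 | ylide of 15 (not isolated) | CCCCCCCCCCCCCCCC(=O)O[C@@H]1CC(C)=C(/C=C/C(C)=C/C=P(c2ccccc2)(c2ccccc2)c2ccccc2)C(C)(C)C1 | intermediate
18 | (3R)-3-(hexadecanoyloxy)-12'-apo-β-caroten-12'-al | CCCCCCCCCCCCCCCC(=O)O[C@@H]1CC(C)=C(/C=C/C(C)=C/C=C/C(C)=C/C=C/C=C(C)/C=O)C(C)(C)C1 | intermediate
19 | (3R)-3-(hexadecanoyloxy)-12'-apo-β-caroten-12'-ol | CCCCCCCCCCCCCCCC(=O)O[C@@H]1CC(C)=C(/C=C/C(C)=C/C=C/C(C)=C/C=C/C=C(C)/CO)C(C)(C)C1 | intermediate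
20 | [(3R)-3-(hexadecanoyloxy)-12'-apo-β-caroten-12'-yl]triphenylphosphonium bromide | CCCCCCCCCCCCCCCC(=O)O[C@@H]1CC(C)=C(/C=C/C(C)=C/C=C/C(C)=C/C=C/C=C(C)/C[P+](c2ccccc2)(c2ccccc2)c2ccccc2)C(C)(C)C1.[Br-] | intermediate
21 | (±)-α-ionone | CC(=O)/C=C/C1C(C)=CCCC1(C)C | starting material
22 | (±)-(2E,4E)-3-methyl-5-(2,6,6-trimethylcyclohex-2-en-1-yl)penta-2,4-dienenitrile | N#C/C=C(C)/C=C/C1C(C)=CCCC1(C)C | intermediate
23 | (±)-(2E,4E)-3-methyl-5-(2,6,6-trimethyl-4-oxocyclohex-2-en-1-yl)penta-2,4-dienenitrile | N#C/C=C(C)/C=C/C1C(C)=CC(=O)CC1(C)C | intermediate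
24 | (2E,4E)-5-[(1R,4R)-4-hydroxy-2,6,6-trimethylcyclohex-2-en-1-yl]-3-methylpenta-2,4-dienenitrile | N#C/C=C(C)/C=C/[C@H]1C(C)=C[C@H](O)CC1(C)C | intermediate
25 | aldimine of 26 (not isolated) | N=C/C=C(C)/C=C/[C@H]1C(C)=C[C@H](O)CC1(C)C | intermediate
26 | (2E,4E)-5-[(1R,4R)-4-hydroxy-2,6,6-trimethylcyclohex-2-en-1-yl]-3-methylpenta-2,4-dienal | O=C/C=C(C)/C=C/[C@H]1C(C)=C[C@H](O)CC1(C)C | intermediate
27 | ylide of 20 (not isolated) | CCCCCCCCCCCCCCCC(=O)O[C@@H]1CC(C)=C(/C=C/C(C)=C/C=C/C(C)=C/C=C/C=C(C)/C=P(c2ccccc2)(c2ccccc2)c2ccccc2)C(C)(C)C1 | intermediate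
28 | (3R,3'R,6'R)-3'-hydroxy-β,ε-caroten-3-yl hexadecanoate (lutein 3-O-palmitate) | CCCCCCCCCCCCCCCC(=O)O[C@@H]1CC(C)=C(/C=C/C(C)=C/C=C/C(C)=C/C=C/C=C(C)/C=C/C=C(C)/C=C/[C@H]2C(C)=C[C@H](O)CC2(C)C)C(C)(C)C1 | target

## Step count and risks

Total: 17 steps. Longest linear sequence: 13 steps (steps 1–12, then step 17).

Steps most likely to fail:

1. Step 8. The delocalised cation may be captured by the weakly nucleophilic acid at an allylic chain position, or lose a proton, faster than the ring is enlarged; part of the stereospecificity at C3 may also be lost if the capture becomes stepwise. The fallback sets out from 11 and comes back at 14, and separates the ring enlargement from the acylation. Compound 11 would be opened in THF/water with catalytic HClO4 at 0 °C, the classical hydrolytic form of the cyclopropylcarbinyl-to-homoallyl rearrangement, in which water in large excess is the nucleophile at C3 (again with inversion). This should give (2E,4E)-5-[(4R)-4-hydroxy-2,6,6-trimethylcyclohex-1-en-1-yl]-3-methylpenta-2,4-dien-1-yl acetate F1. Its secondary hydroxyl is then esterified with palmitoyl chloride, pyridine and DMAP in CH2Cl2 to return to 14.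

2. Step 15. Reagent control may be incomplete in one enantiomeric series of the racemic ketone (substrate bias overriding the catalyst), which lowers the enantiomeric purity of the trans alcohol, and the two diastereomers may separate poorly. The fallback sets out from 23 and comes back at 24. Compound 23 would be reduced without a chiral reagent (NaBH4, CeCl3·7H2O, MeOH, −20 °C; Luche reduction), and the racemic trans alcohol rac-(2E,4E)-5-[(1R*,4R*)-4-hydroxy-2,6,6-trimethylcyclohex-2-en-1-yl]-3-methylpenta-2,4-dienenitrile F2 separated from the cis racemate by chromatography. Kinetic resolution by lipase-catalysed transesterification (Pseudomonas lipase, vinyl acetate, t-BuOMe) is expected to acylate the (R)-carbinol. This should give (1R,4R)-4-[(1E,3E)-4-cyano-3-methylbuta-1,3-dien-1-yl]-3,5,5-trimethylcyclohex-2-en-1-yl acetate F3, separable from the unreacted enantiomeric alcohol; methanolysis of it (K2CO3, MeOH) returns to 24. Should the enzyme prefer the other enantiomer, 24 is the alcohol that is left.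

3. Step 6. Hydride delivery may be steered by the primary alkoxide (1,4-reduction of the enyne to an allene), the diene may be over-reduced, or hydroalumination at the hindered tertiary alkoxide may stay incomplete. The fallback sets out from 7 and 6 and comes back at 10; it forms the E-alkene before the C–C bond is made. Compound 7 would be silylated (TBSCl, imidazole, DMF) to tert-butyldimethyl{[(E)-3-methylpent-2-en-4-yn-1-yl]oxy}silane F4. Hydrozirconation (Cp2Zr(H)Cl, THF) and iodinolysis give tert-butyl{[(2E,4E)-5-iodo-3-methylpenta-2,4-dien-1-yl]oxy}dimethylsilane F5. Iodine–lithium exchange (t-BuLi, Et2O, −78 °C) and addition of the dienyllithium to ketone 6 give (1S,2R,5S)-2-[(1E,3E)-5-(tert-butyldimethylsilyloxy)-3-methylpenta-1,3-dien-1-yl]-1,3,3-trimethylbicyclo[3.1.0]hexan-2-ol F6, and TBAF in THF returns to 10.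

Further compounds
F1 | step 8 | (2E,4E)-5-[(4R)-4-hydroxy-2,6,6-trimethylcyclohex-1-en-1-yl]-3-methylpenta-2,4-dien-1-yl acetate | O[C@@H]1CC(C)=C(/C=C/C(C)=C/COC(C)=O)C(C)(C)C1
F2 | step 15 | rac-(2E,4E)-5-[(1R*,4R*)-4-hydroxy-2,6,6-trimethylcyclohex-2-en-1-yl]-3-methylpenta-2,4-dienenitrile (racemate, one enantiomer drawn) | N#C/C=C(C)/C=C/[C@H]1C(C)=C[C@H](O)CC1(C)C
F3 | step 15 | (1R,4R)-4-[(1E,3E)-4-cyano-3-methylbuta-1,3-dien-1-yl]-3,5,5-trimethylcyclohex-2-en-1-yl acetate | N#C/C=C(C)/C=C/[C@H]1C(C)=C[C@H](OC(C)=O)CC1(C)C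
F4 | step 6 | tert-butyldimethyl{[(E)-3-methylpent-2-en-4-yn-1-yl]oxy}silane | C#C/C(C)=C/CO[Si](C)(C)C(C)(C)C
F5 | step 6 | tert-butyl{[(2E,4E)-5-iodo-3-methylpenta-2,4-dien-1-yl]oxy}dimethylsilane | I/C=C/C(C)=C/CO[Si](C)(C)C(C)(C)C
F6 | step 6 | (1S,2R,5S)-2-[(1E,3E)-5-(tert-butyldimethylsilyloxy)-3-methylpenta-1,3-dien-1-yl]-1,3,3-trimethylbicyclo[3.1.0]hexan-2-ol | O[C@]1(/C=C/C(C)=C/CO[Si](C)(C)C(C)(C)C)C(C)(C)C[C@@H]2C[C@]12C
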